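**Retrosynthetic overview**

- Feature: ring A is the ten-membered carbocycle C1–C10 and ring B the oxirane on C9–C10. C1(OAc)–C2(iPr)–C3(OBz) is an aldol array whose C1 carbinol adjoins the oxirane carbon C10, so a C2 enolate of a C3 ketone can close ring A on a 2,3-epoxy aldehyde.
- C3 benzoate and C1 acetate ⇒ C1-hydroxy C3-ketone, by anti-selective Evans–Tishchenko reduction with acetaldehyde, then benzoylation.
- Ring A ⇒ acyclic C2-bromo C3-ketone carrying the cis-epoxy aldehyde; the C1–C2 bond is made by a SmI2 Reformatsky-type macro-aldol.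
- Acyclic chain ⇒ nerol (C1, C4–C10, both methyls) and (R)-2-hydroxy-3-methylbutanoic acid (C2, C3, isopropyl): SeO2 oxidation at C4, allylbarium addition to the α-silyloxy aldehyde (C3–C4), C2–O to C2–Br by SN2, Sharpless epoxidation of the (Z)-allylic alcohol.
- Ring order: ring B (oxirane) first, ring A (carbocycle) second.

Key step: step 14

Remark: ring atoms are numbered C1(OAc)–C2(iPr)–C3(OBz)–C4–C5(Me)=C6–C7–C8–C9(Me)–C10 with the oxirane on C9–C10 (target 1R,2R,3S,5E,9S,10R), and this numbering is kept for the acyclic intermediates. C2 becomes a planar enolate carbon in the key step, so either enantiomer of the hydroxy acid would serve; the (R)-acid is taken so that the single SN2 inversion gives the (S)-bromide, and the C3 carbinol of the coupling step is carried as an epimer mixture into its oxidation.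

**Route**

Step 1
Reactants: 1 (2R)-2-hydroxy-3-methylbutanoic acid
Product: 2 methyl (2R)-2-hydroxy-3-methylbutanoate
Conditions: MeOH, H2SO4 (cat.), reflux
Reagents that add atoms: methanol, CO
Why: Fischer esterification acts on the carboxyl group only and leaves the C2 stereocentre untouched.

Step 2
Reactants: 2 methyl (2R)-2-hydroxy-3-methylbutanoate
Product: 3 methyl (2R)-3-methyl-2-[(triethylsilyl)oxy]butanoate
Conditions: Et3SiCl, imidazole, DMF, 0 °C → rt
Reagents that add atoms: chlorotriethylsilane, CC[Si](Cl)(CC)CC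
Why: Imidazole-mediated silylation gives a triethylsilyl ether that withstands hydride and organobarium reagents and can later be cleaved by mild acid beside a tert-butyldiphenylsilyl ether.

Step 3
Reactants: 3 methyl (2R)-3-methyl-2-[(triethylsilyl)oxy]butanoate
Product: 4 (2R)-3-methyl-2-[(triethylsilyl)oxy]butanal
Conditions: i-Bu2AlH (1.1 equiv), CH2Cl2, −78 °C; MeOH, then aq. potassium sodium tartrate
Reagents that add atoms: none
Why: Partial reduction of an α-silyloxy methyl ester with i-Bu2AlH is arrested at the aldehyde stage at −78 °C, and the aldehyde is used at once so that C2 does not epimerise.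

Step 4
Reactants: 5 nerol, (2Z)-3,7-dimethylocta-2,6-dien-1-ol
Product: 6 tert-butyl{[(2Z)-3,7-dimethylocta-2,6-dien-1-yl]oxy}diphenylsilane
Conditions: t-BuPh2SiCl, imidazole, DMF, 0 °C → rt
Reagents that add atoms: tert-butyl(chloro)diphenylsilane, CC(C)(C)[Si](Cl)(c1ccccc1)c1ccccc1
Why: Silylation of the primary allylic alcohol gives a robust ether that deactivates the neighbouring alkene toward the next oxidation and survives every step up to step 11.

Step 5
Reactants: 6 tert-butyl{[(2Z)-3,7-dimethylocta-2,6-dien-1-yl]oxy}diphenylsilane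
Product: 7 (2E,6Z)-8-[(tert-butyldiphenylsilyl)oxy]-2,6-dimethylocta-2,6-dien-1-ol
Conditions: SeO2 (0.1 equiv), t-BuOOH (2 equiv), salicylic acid (0.1 equiv), CH2Cl2, 0 °C → rt
Reagents that add atoms: tert-butyl hydroperoxide, CC(C)(C)OO; selenium dioxide, O=[Se]=O
Why: Catalytic SeO2/t-BuOOH allylic oxidation (ene reaction, then [2,3]-sigmatropic shift) attacks the electron-rich terminal trisubstituted alkene at its (E)-methyl group and so should give the (E)-allylic alcohol at C4, sparing the alkene next to the silyloxy group.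

Step 6
Reactants: 7 (2E,6Z)-8-[(tert-butyldiphenylsilyl)oxy]-2,6-dimethylocta-2,6-dien-1-ol
Product: 8 tert-butyl{[(2Z,6E)-8-chloro-3,7-dimethylocta-2,6-dien-1-yl]oxy}diphenylsilane
Conditions: N-chlorosuccinimide, Me2S, CH2Cl2, −20 → 0 °C
Reagents that add atoms: N-chlorosuccinimide, O=C1CCC(=O)N1Cl
Why: Corey–Kim chlorination replaces the activated primary allylic hydroxyl by chloride in a direct SN2 step, without allylic transposition or E/Z scrambling, and leaves the silyl ether alone.

Step 7
Reactants: 8 tert-butyl{[(2Z,6E)-8-chloro-3,7-dimethylocta-2,6-dien-1-yl]oxy}diphenylsilane; 4 (2R)-3-methyl-2-[(triethylsilyl)oxy]butanal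
Product: 10 (3R,6E,10Z)-12-[(tert-butyldiphenylsilyl)oxy]-2,6,10-trimethyl-3-[(triethylsilyl)oxy]dodeca-6,10-dien-4-ol (both C4 epimers; C4 here is ring atom C3), via allylbarium chloride 9 (not isolated)
Conditions: BaI2, lithium biphenylide (2 equiv), THF, rt; 8, −78 °C; then 4, −78 °C; aq. NH4Cl at −78 °C
Reagents that add atoms: none
Why: An allylbarium chloride made from the allylic chloride and zerovalent barium at −78 °C adds to aldehydes at its α-carbon with retention of the (E)-alkene geometry (allylbarium carbonyl addition), so the C3–C4 bond should form without transposition; the C3 carbinol arises as an epimer mixture that step 8 erases, and the cold quench prevents 1,2-silyl migration.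

Step 8
Reactants: 10 (3R,6E,10Z)-12-[(tert-butyldiphenylsilyl)oxy]-2,6,10-trimethyl-3-[(triethylsilyl)oxy]dodeca-6,10-dien-4-ol
Product: 11 (3R,6E,10Z)-12-[(tert-butyldiphenylsilyl)oxy]-2,6,10-trimethyl-3-[(triethylsilyl)oxy]dodeca-6,10-dien-4-one
Conditions: Dess–Martin periodinane, NaHCO3, CH2Cl2, 0 °C → rt
Reagents that add atoms: none
Why: Buffered Dess–Martin oxidation converts both carbinol epimers into the C3 ketone under neutral conditions that should not move the β,γ-alkene into conjugation or disturb the silyl ethers.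

Step 9
Reactants: 11 (3R,6E,10Z)-12-[(tert-butyldiphenylsilyl)oxy]-2,6,10-trimethyl-3-[(triethylsilyl)oxy]dodeca-6,10-dien-4-one
Product: 12 (3R,6E,10Z)-12-[(tert-butyldiphenylsilyl)oxy]-3-hydroxy-2,6,10-trimethyldodeca-6,10-dien-4-one
Conditions: pyridinium p-toluenesulfonate (cat.), MeOH–CH2Cl2, 0 °C → rt
Reagents that add atoms: none
Why: Acid-catalysed methanolysis cleaves the triethylsilyl ether far faster than the acid-stable tert-butyldiphenylsilyl ether (selective silyl ether solvolysis) and frees the C2 hydroxyl without enolising the ketone.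

Step 10
Reactants: 12 (3R,6E,10Z)-12-[(tert-butyldiphenylsilyl)oxy]-3-hydroxy-2,6,10-trimethyldodeca-6,10-dien-4-one
Product: 14 (3S,6E,10Z)-3-bromo-12-[(tert-butyldiphenylsilyl)oxy]-2,6,10-trimethyldodeca-6,10-dien-4-one, via mesylate 13 (not isolated)
Conditions: MsCl (1.3 equiv), Et3N (1.2 equiv), THF, −20 °C; then LiBr (5 equiv), 0 °C → rt
Reagents that add atoms: lithium bromide, [Li+].[Br-]
Why: Mesylation followed by bromide displacement is an SN2 substitution accelerated by the adjacent carbonyl group, so the C2 bromide should form with inversion (R alcohol to S bromide), and the base is kept below the amount of MsCl so that none remains to eliminate HBr.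

Step 11
Reactants: 14 (3S,6E,10Z)-3-bromo-12-[(tert-butyldiphenylsilyl)oxy]-2,6,10-trimethyldodeca-6,10-dien-4-one
Product: 15 (3S,6E,10Z)-3-bromo-12-hydroxy-2,6,10-trimethyldodeca-6,10-dien-4-one
Conditions: HF·pyridine, THF, 0 °C → rt (polyethylene vessel)
Reagents that add atoms: none
Why: Fluoride-driven desilylation under acidic, non-basic conditions frees the (Z)-allylic alcohol while the base-sensitive α-bromo β',γ'-unsaturated ketone stays intact.

Step 12
Reactants: 15 (3S,6E,10Z)-3-bromo-12-hydroxy-2,6,10-trimethyldodeca-6,10-dien-4-one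
Product: 16 (3S,6E)-3-bromo-9-[(2S,3R)-3-(hydroxymethyl)-2-methyloxiran-2-yl]-2,6-dimethylnon-6-en-4-one
Conditions: Ti(OiPr)4 (0.1 equiv), D-(−)-diethyl tartrate (0.12 equiv), t-BuOOH (anhydrous, 2 equiv), 4 Å molecular sieves, CH2Cl2, −20 °C; aq. tartaric acid work-up
Reagents that add atoms: tert-butyl hydroperoxide, CC(C)(C)OO
Why: Katsuki–Sharpless asymmetric epoxidation of the nerol-type (Z)-allylic alcohol with the D-(−)-tartrate ligand delivers oxygen under reagent control to the face that gives the cis-oxirane with C9 S and C10 R (ring B), stereospecifically from the Z-alkene, while the C5=C6 alkene has no allylic hydroxyl and is not epoxidised.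

Step 13
Reactants: 16 (3S,6E)-3-bromo-9-[(2S,3R)-3-(hydroxymethyl)-2-methyloxiran-2-yl]-2,6-dimethylnon-6-en-4-one
Product: 17 (2S,3S)-3-[(3E,7S)-7-bromo-4,8-dimethyl-6-oxonon-3-en-1-yl]-3-methyloxirane-2-carbaldehyde
Conditions: Dess–Martin periodinane, NaHCO3, CH2Cl2, 0 °C
Reagents that add atoms: none
Why: Buffered Dess–Martin oxidation of the primary epoxy alcohol gives the 2,3-epoxy aldehyde without touching the oxirane stereocentres or the bromo ketone, and the aldehyde is taken on directly.

Step 14
Reactants: 17 (2S,3S)-3-[(3E,7S)-7-bromo-4,8-dimethyl-6-oxonon-3-en-1-yl]-3-methyloxirane-2-carbaldehyde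
Product: 20 (1R,2R,3S,6E,10S)-2-hydroxy-6,10-dimethyl-3-(propan-2-yl)-11-oxabicyclo[8.1.0]undec-6-en-4-one, via samarium enolate 18 (not isolated), via samarium aldolate 19 (not isolated)
Conditions: SmI2 (2.2 equiv, 0.1 M in THF) added over 2 h to 17 (0.003 M in THF), −78 °C; aq. NH4Cl at −78 °C
Reagents that add atoms: none
Why: Two single-electron transfers from divalent samarium cleave the C2–Br bond and give the trivalent samarium enolate of the C3 ketone at C2 only, so the more acidic allylic C4 is never deprotonated, and the oxophilic metal then binds the C1 aldehyde oxygen and the enolate adds through a six-membered chelated transition state. The closest known reaction type is the SmI2-promoted intramolecular Reformatsky-type aldol of α-bromo ketones that carry a remote aldehyde, which is used to close medium carbocycles. Ring A closes in a 10-(enolendo)-exo-trig mode by forming C1–C2. C1 is controlled by the adjacent cis-oxirane: in the Felkin–Anh arrangement the C10–O bond is turned away from the incoming enolate, which passes the C10 hydrogen and should give the erythro epoxy alcohol (C1 R); C2 is controlled in the chelate, where C10 and the isopropyl group both sit equatorial, which is the anti aldolate, and retro-aldol equilibration of the samarium aldolate leads to the same more stable chelate. The step needs C–Br reduction ahead of single-electron reduction of the epoxy aldehyde, which the much faster reduction of α-bromo ketones, the absence of HMPA and proton sources and the slow addition of only two equivalents of SmI2 at −78 °C secure, while high dilution suppresses intermolecular aldol addition. Either C2 epimer of the bromide gives the same enolate.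

Step 15
Reactants: 20 (1R,2R,3S,6E,10S)-2-hydroxy-6,10-dimethyl-3-(propan-2-yl)-11-oxabicyclo[8.1.0]undec-6-en-4-one
Product: 22 (1R,2R,3R,4S,6E,10S)-4-hydroxy-6,10-dimethyl-3-(propan-2-yl)-11-oxabicyclo[8.1.0]undec-6-en-2-yl acetate, via samarium hemiacetalate 21 (not isolated)
Conditions: CH3CHO (6 equiv, freshly distilled), SmI2 (0.3 equiv), THF, −10 °C
Reagents that add atoms: acetaldehyde, CC=O
Why: In the Evans–Tishchenko reduction the C1 hydroxyl forms a samarium-bound hemiacetal with acetaldehyde whose hydride is delivered intramolecularly to the C3 ketone through a six-membered chair, so the C1 oxygen should emerge as the acetate and the new C3 hydroxyl 1,3-anti to it (C3 S), whatever the C2 substituent.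

Step 16
Reactants: 22 (1R,2R,3R,4S,6E,10S)-4-hydroxy-6,10-dimethyl-3-(propan-2-yl)-11-oxabicyclo[8.1.0]undec-6-en-2-yl acetate
Product: 23 (1R,2R,3R,4S,6E,10S)-2-(acetyloxy)-6,10-dimethyl-3-(propan-2-yl)-11-oxabicyclo[8.1.0]undec-6-en-4-yl benzoate (CNP0112246.1)
Conditions: BzCl, pyridine, DMAP (cat.), CH2Cl2, 0 °C → rt
Reagents that add atoms: benzoyl chloride, O=C(Cl)c1ccccc1
Why: DMAP-catalysed acylation of the remaining secondary C3 hydroxyl with benzoyl chloride proceeds with retention at carbon, at low temperature to avoid 1,3-acetyl migration, and completes the target.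

**Compound list**

1 | (2R)-2-hydroxy-3-methylbutanoic acid | CC(C)[C@@H](O)C(=O)O | starting material
2 | methyl (2R)-2-hydroxy-3-methylbutanoate | CC(C)[C@@H](O)C(=O)OC | intermediate
3 | methyl (2R)-3-methyl-2-[(triethylsilyl)oxy]butanoate | CC(C)[C@@H](O[Si](CC)(CC)CC)C(=O)OC | intermediate
4 | (2R)-3-methyl-2-[(triethylsilyl)oxy]butanal | CC(C)[C@@H](O[Si](CC)(CC)CC)C=O | intermediate
5 | nerol, (2Z)-3,7-dimethylocta-2,6-dien-1-ol | CC(C)=CCC/C(C)=C\CO | starting material
6 | tert-butyl{[(2Z)-3,7-dimethylocta-2,6-dien-1-yl]oxy}diphenylsilane | CC(C)=CCC/C(C)=C\CO[Si](c1ccccc1)(c1ccccc1)C(C)(C)C | intermediate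
7 | (2E,6Z)-8-[(tert-butyldiphenylsilyl)oxy]-2,6-dimethylocta-2,6-dien-1-ol | OC/C(C)=C/CC/C(C)=C\CO[Si](c1ccccc1)(c1ccccc1)C(C)(C)C | intermediate
8 | tert-butyl{[(2Z,6E)-8-chloro-3,7-dimethylocta-2,6-dien-1-yl]oxy}diphenylsilane | ClC/C(C)=C/CC/C(C)=C\CO[Si](c1ccccc1)(c1ccccc1)C(C)(C)C | intermediate
9 | {(2E,6Z)-8-[(tert-butyldiphenylsilyl)oxy]-2,6-dimethylocta-2,6-dien-1-yl}barium chloride | Cl[Ba]C/C(C)=C/CC/C(C)=C\CO[Si](c1ccccc1)(c1ccccc1)C(C)(C)C | intermediate (not isolated)
10 | (3R,6E,10Z)-12-[(tert-butyldiphenylsilyl)oxy]-2,6,10-trimethyl-3-[(triethylsilyl)oxy]dodeca-6,10-dien-4-ol, both C4 epimers | CC(C)[C@@H](O[Si](CC)(CC)CC)C(O)C/C(C)=C/CC/C(C)=C\CO[Si](c1ccccc1)(c1ccccc1)C(C)(C)C | intermediate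
11 | (3R,6E,10Z)-12-[(tert-butyldiphenylsilyl)oxy]-2,6,10-trimethyl-3-[(triethylsilyl)oxy]dodeca-6,10-dien-4-one | CC(C)[C@@H](O[Si](CC)(CC)CC)C(=O)C/C(C)=C/CC/C(C)=C\CO[Si](c1ccccc1)(c1ccccc1)C(C)(C)C | intermediate
12 | (3R,6E,10Z)-12-[(tert-butyldiphenylsilyl)oxy]-3-hydroxy-2,6,10-trimethyldodeca-6,10-dien-4-one | CC(C)[C@@H](O)C(=O)C/C(C)=C/CC/C(C)=C\CO[Si](c1ccccc1)(c1ccccc1)C(C)(C)C | intermediate
13 | (3R,6E,10Z)-12-[(tert-butyldiphenylsilyl)oxy]-2,6,10-trimethyl-4-oxododeca-6,10-dien-3-yl methanesulfonate | CC(C)[C@@H](OS(C)(=O)=O)C(=O)C/C(C)=C/CC/C(C)=C\CO[Si](c1ccccc1)(c1ccccc1)C(C)(C)C | intermediate (not isolated)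
14 | (3S,6E,10Z)-3-bromo-12-[(tert-butyldiphenylsilyl)oxy]-2,6,10-trimethyldodeca-6,10-dien-4-one | CC(C)[C@H](Br)C(=O)C/C(C)=C/CC/C(C)=C\CO[Si](c1ccccc1)(c1ccccc1)C(C)(C)C | intermediate
15 | (3S,6E,10Z)-3-bromo-12-hydroxy-2,6,10-trimethyldodeca-6,10-dien-4-one | CC(C)[C@H](Br)C(=O)C/C(C)=C/CC/C(C)=C\CO | intermediate
16 | (3S,6E)-3-bromo-9-[(2S,3R)-3-(hydroxymethyl)-2-methyloxiran-2-yl]-2,6-dimethylnon-6-en-4-one | CC(C)[C@H](Br)C(=O)C/C(C)=C/CC[C@]1(C)O[C@@H]1CO | intermediate
17 | (2S,3S)-3-[(3E,7S)-7-bromo-4,8-dimethyl-6-oxonon-3-en-1-yl]-3-methyloxirane-2-carbaldehyde (key-step precursor) | CC(C)[C@H](Br)C(=O)C/C(C)=C/CC[C@]1(C)O[C@@H]1C=O | intermediate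
18 | diiodosamarium C2=C3 enolate of 17 (trivalent samarium; enolate geometry not fixed) | CC(C)C=C(O[Sm](I)I)C/C(C)=C/CC[C@]1(C)O[C@@H]1C=O | intermediate (not isolated)
19 | diiodosamarium C1 alkoxide of 20 (trivalent samarium aldolate) | I[Sm](I)O[C@@H]1[C@H](C(C)C)C(=O)C/C(C)=C/CC[C@]2(C)O[C@H]12 | intermediate (not isolated)
20 | (1R,2R,3S,6E,10S)-2-hydroxy-6,10-dimethyl-3-(propan-2-yl)-11-oxabicyclo[8.1.0]undec-6-en-4-one (key-step product) | O[C@@H]1[C@H](C(C)C)C(=O)C/C(C)=C/CC[C@]2(C)O[C@H]12 | intermediate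
21 | samarium-bound hemiacetal of the C1 hydroxyl of 20 with acetaldehyde (trivalent samarium; ligands simplified to iodide; hemiacetal carbon undefined) | CC(O[Sm](I)I)O[C@@H]1[C@H](C(C)C)C(=O)C/C(C)=C/CC[C@]2(C)O[C@H]12 | intermediate (not isolated)
22 | (1R,2R,3R,4S,6E,10S)-4-hydroxy-6,10-dimethyl-3-(propan-2-yl)-11-oxabicyclo[8.1.0]undec-6-en-2-yl acetate | CC(=O)O[C@@H]1[C@H](C(C)C)[C@@H](O)C/C(C)=C/CC[C@]2(C)O[C@H]12 | intermediate
23 | (1R,2R,3R,4S,6E,10S)-2-(acetyloxy)-6,10-dimethyl-3-(propan-2-yl)-11-oxabicyclo[8.1.0]undec-6-en-4-yl benzoate | CC(=O)O[C@@H]1[C@H](C(C)C)[C@@H](OC(=O)c2ccccc2)C/C(C)=C/CC[C@]2(C)O[C@H]12 | target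

**Step count and risks**

Total step count: 16. Longest linear sequence: 13 steps (steps 4–16 from nerol; the branch from the hydroxy acid, steps 1–3 and 7–16, is equally long).

Most likely to fail:

1. Step 14 (macro-aldol). What may go wrong: single-electron reduction of the α,β-epoxy aldehyde (ketyl formation with opening of the oxirane, or pinacol coupling) competing with C–Br reduction; proton transfer from C4 to the C2 enolate before closure; or oligomerisation. Facial control at C1 and the anti C1/C2 relation are also not guaranteed, since a samarium chelate that includes the oxirane oxygen would favour the threo isomer. Fallback: the same C1–C2 bond is closed by a hydride-triggered reductive aldol, a two-electron process in place of the electron-transfer enolate formation. It sets out from chloride 8 and comes back at 20. The allylbarium chloride 9 is added at −78 °C to 3-methylbut-2-enal to give the dienol F1. MnO2 in CH2Cl2 oxidises this allylic alcohol to the isopropylidene enone F2. HF·pyridine frees the allylic alcohol F3. Sharpless epoxidation with D-(−)-diethyl tartrate gives the epoxy alcohol F4. Buffered Dess–Martin oxidation gives the epoxy aldehyde F5. Treating F5 at high dilution in toluene with [(Ph3P)CuH]6 adds hydride to the β-carbon of the enone, which creates the isopropyl group, and the copper enolate at C2 adds to the C1 aldehyde to give 20.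

2. Step 15 (Evans–Tishchenko). What may go wrong: opening of the oxirane by the Lewis-acidic trivalent samarium alkoxide, migration of the acetyl group from the C1 to the C3 oxygen, retro-aldol opening of ring A, or a ring conformation that does not allow the chair needed for hydride delivery. Fallback: reduction and acylation are separated. It sets out from 20 and comes back at 23. Me4NBH(OAc)3 in MeCN–AcOH at −30 °C (hydroxyl-directed Saksena–Evans reduction, hydride delivered from the C1-bound borate) should give the 1,3-anti diol F6. Benzoyl chloride (1 equiv) with 2,4,6-collidine at −40 °C is expected to acylate the C3 hydroxyl, which has a methylene neighbour, ahead of the C1 hydroxyl, which is flanked by C2 and the oxirane, giving the C3 monobenzoate F7. Acetic anhydride, pyridine and DMAP then acetylate C1 and give 23.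

3. Step 7 (allylbarium coupling). What may go wrong: loss of α-regioselectivity or of the E geometry by equilibration of the allylbarium, homocoupling of the allylic chloride, or 1,2-migration of the triethylsilyl group in the barium alkoxide. Fallback: the C3–C4 bond is made by acylation of a sulfone-stabilised allyl anion. It sets out from 8 and comes back at 11. PhSO2Na in DMF gives the allylic sulfone F8. Deprotonation with n-BuLi (2 equiv) in THF at −78 °C and acylation with ester 3 gives the β-keto sulfone F9. Reductive desulfonylation with aluminium amalgam Al(Hg) in aqueous THF at 0 °C removes the sulfonyl group, kinetic protonation keeps the alkene at C5=C6, and ketone 11 results.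

**Further compounds**

F1 | step 14 | (6E,10Z)-12-[(tert-butyldiphenylsilyl)oxy]-2,6,10-trimethyldodeca-2,6,10-trien-4-ol (racemic at C4) | CC(C)=CC(O)C/C(C)=C/CC/C(C)=C\CO[Si](c1ccccc1)(c1ccccc1)C(C)(C)C
F2 | step 14 | (6E,10Z)-12-[(tert-butyldiphenylsilyl)oxy]-2,6,10-trimethyldodeca-2,6,10-trien-4-one | CC(C)=CC(=O)C/C(C)=C/CC/C(C)=C\CO[Si](c1ccccc1)(c1ccccc1)C(C)(C)C
F3 | step 14 | (6E,10Z)-12-hydroxy-2,6,10-trimethyldodeca-2,6,10-trien-4-one | CC(C)=CC(=O)C/C(C)=C/CC/C(C)=C\CO
F4 | step 14 | (6E)-9-[(2S,3R)-3-(hydroxymethyl)-2-methyloxiran-2-yl]-2,6-dimethylnona-2,6-dien-4-one | CC(C)=CC(=O)C/C(C)=C/CC[C@]1(C)O[C@@H]1CO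
F5 | step 14 | (2S,3S)-3-[(3E)-4,8-dimethyl-6-oxonona-3,7-dien-1-yl]-3-methyloxirane-2-carbaldehyde | CC(C)=CC(=O)C/C(C)=C/CC[C@]1(C)O[C@@H]1C=O
F6 | step 15 | (1R,2R,3R,4S,6E,10S)-6,10-dimethyl-3-(propan-2-yl)-11-oxabicyclo[8.1.0]undec-6-ene-2,4-diol | O[C@@H]1[C@H](C(C)C)[C@@H](O)C/C(C)=C/CC[C@]2(C)O[C@H]12
F7 | step 15 | (1R,2R,3S,4S,6E,10S)-2-hydroxy-6,10-dimethyl-3-(propan-2-yl)-11-oxabicyclo[8.1.0]undec-6-en-4-yl benzoate | O[C@@H]1[C@H](C(C)C)[C@@H](OC(=O)c2ccccc2)C/C(C)=C/CC[C@]2(C)O[C@H]12
F8 | step 7 | tert-butyl{[(2Z,6E)-8-(benzenesulfonyl)-3,7-dimethylocta-2,6-dien-1-yl]oxy}diphenylsilane | O=S(=O)(C/C(C)=C/CC/C(C)=C\CO[Si](c1ccccc1)(c1ccccc1)C(C)(C)C)c1ccccc1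
F9 | step 7 | (3R,6E,10Z)-5-(benzenesulfonyl)-12-[(tert-butyldiphenylsilyl)oxy]-2,6,10-trimethyl-3-[(triethylsilyl)oxy]dodeca-6,10-dien-4-one (both C5 epimers) | CC(C)[C@@H](O[Si](CC)(CC)CC)C(=O)C(S(=O)(=O)c1ccccc1)/C(C)=C/CC/C(C)=C\CO[Si](c1ccccc1)(c1ccccc1)C(C)(C)C
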